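**Plan**

1. Locants and rings: unit a is the dihydrobenzofuran O11b–C7a–C8a, with ring A (4-oxyphenyl) on C7a and ring B (3,5-dioxyphenyl, C9a–C14a) on C8a. Unit b is the central ring D (C9b–C14b) with C8b (CH2) and C7b (H, carrying ring C, 4-oxyphenyl), C7b–C10a closing the seven-membered ring. Unit c is the dihydrobenzofuran O13b–C7c–C8c on C13b/C14b, with ring E (4-oxyphenyl) on C7c and ring F (3,5-dioxyphenyl) on C8c.
2. Retrosynthesis cuts, in order: the seven O-benzyl groups; the dihydrofuran of unit c in one operation (O13b–C7c, C7c–C8c, C8c–ring F); C7b–C10a of the seven-membered ring; the dihydrofuran of unit a by the same operation (O11b–C7a, C7a–C8a, C8a–ring B); the formyl, bromo and styryl groups of ring D back to 5-iodoresorcinol.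
3. Forward: Heck stilbene, then formyl and bromo handles on ring D, dihydrofuran of unit a, seven-membered ring (Friedel–Crafts), bromide to aldehyde, dihydrofuran of unit c, debenzylation.
4. Enabling feature: on each flank of ring D a phenolic oxygen (O11b, O13b) is ortho to a ring carbon (C10b, C14b) that carries a benzhydryl carbon (C8a, C8c). Ring D can therefore be dearomatised to an o-quinone methide (C13b=O/C14b=C8c); rearomatisation drives C–C bond formation with a benzylic sulfur ylide, and the phenoxide then closes the furan at the ylide carbon.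
5. Stereochemistry: C7a/C8a (S,S) from the (1R,4R,5R)-isothiocineole ylide; C7b (S) from C8a during ring closure; C7c/C8c (R,R) from the (1S,4S,5S)-isothiocineole ylide. The two dihydrofurans are locally enantiomeric, so the seven-membered ring is closed between the two annulations, before ring F exists and could compete with ring B.

Key step: step 11

Assumption: the isothiocineole benzylic ylide is taken to add to an o-quinone methide with the same ylide-face preference as in its benzylidene transfer to aldehydes; if the sense proves opposite, the two enantiomeric sulfonium salts are exchanged between steps 6 and 11.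
Assumption: both enantiomers of isothiocineole are purchased (otherwise one step each from limonene, sulfur and γ-terpinene), and S-alkylation is taken to occur on the exo lone pair (syn to the one-carbon bridge), giving one sulfonium epimer.

**Step 1**
Reactants: 1 5-iodobenzene-1,3-diol; 2 1-(benzyloxy)-4-ethenylbenzene
Product: 3 5-[(E)-2-(4-benzyloxyphenyl)ethenyl]benzene-1,3-diol
Conditions: Pd(OAc)2 (cat.), Et3N, DMF, 90 °C
Reagents that add atoms: none
Why: Heck reaction of an aryl iodide with a styrene; syn insertion and syn β-hydride elimination should give the E-stilbene, and free phenols are tolerated.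

**Step 2**
Reactants: 3 5-[(E)-2-(4-benzyloxyphenyl)ethenyl]benzene-1,3-diol
Product: 4 2-[(E)-2-(4-benzyloxyphenyl)ethenyl]-4,6-dihydroxybenzaldehyde
Conditions: POCl3, DMF, MeCN, 0 °C → rt; then H2O, 50 °C
Reagents that add atoms: N,N-dimethylformamide, CN(C)C=O; water, O
Why: Vilsmeier–Haack formylation of a 5-substituted resorcinol should go para to one hydroxyl and ortho to the other (C10b, next to the styryl group), the position between the two hydroxyls being the less reactive one.

**Step 3**
Reactants: 4 2-[(E)-2-(4-benzyloxyphenyl)ethenyl]-4,6-dihydroxybenzaldehyde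
Product: 5 3-bromo-2-[(E)-2-(4-benzyloxyphenyl)ethenyl]-4,6-dihydroxybenzaldehyde
Conditions: NBS (1.0 equiv), MeCN, −20 °C
Reagents that add atoms: N-bromosuccinimide, O=C1CCC(=O)N1Br
Why: electrophilic aromatic bromination of a 2,4-dihydroxybenzaldehyde should occur para to the chelated hydroxyl (C14b), and the phenol ring should react faster than the stilbene double bond.

**Step 4**
Reactants: 5 3-bromo-2-[(E)-2-(4-benzyloxyphenyl)ethenyl]-4,6-dihydroxybenzaldehyde
Product: 6 3-bromo-2-[(E)-2-(4-benzyloxyphenyl)ethenyl]-4,6-bis(tert-butoxycarbonyloxy)benzaldehyde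
Conditions: Boc2O (2.5 equiv), DMAP (cat.), i-Pr2NEt, THF, rt
Reagents that add atoms: di-tert-butyl dicarbonate, CC(C)(C)OC(=O)OC(=O)OC(C)(C)C
Why: DMAP-catalysed O-acylation turns both phenols into aryl tert-butyl carbonates; the one on O11b beside the aldehyde is the relay group for o-quinone methide formation, the other masks O13b.

**Step 5**
Reactants: 7 (1R,4R,5R)-isothiocineole; 8 1-(benzyloxy)-4-(chloromethyl)benzene
Product: 9 S-[4-(benzyloxy)benzyl] sulfonium tetrafluoroborate of (1R,4R,5R)-isothiocineole (benzyl exo on sulfur)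
Conditions: NaBF4, CH2Cl2–H2O, rt
Reagents that add atoms: sodium tetrafluoroborate, [Na+].F[B-](F)(F)F
Why: S-alkylation of the sulfide by the reactive 4-alkoxybenzyl chloride, pulled forward by exchange to the non-nucleophilic anion; attack through the exo lone pair should give one sulfonium epimer.

**Step 6**
Reactants: 6 3-bromo-2-[(E)-2-(4-benzyloxyphenyl)ethenyl]-4,6-bis(tert-butoxycarbonyloxy)benzaldehyde; 10 1,3-bis(benzyloxy)-5-bromobenzene; 9 sulfonium tetrafluoroborate of (1R,4R,5R)-isothiocineole
Product: 14 tert-butyl (2S,3S)-2-(4-benzyloxyphenyl)-3-[3,5-bis(benzyloxy)phenyl]-5-bromo-4-[(E)-2-(4-benzyloxyphenyl)ethenyl]-2,3-dihydro-1-benzofuran-6-yl carbonate (trans; dihydrofuran of unit a), via carbonate-shifted phenoxide 11 (not isolated), via o-quinone methide 12 (not isolated), via betaine 13 (not isolated)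
Conditions: 10, Mg, THF (Grignard reagent, 1.0 equiv); 6, THF, −78 °C; then ylide from 9 and LiN(SiMe3)2 (THF, −78 °C); −78 → 0 °C
Reagents that add atoms: none
Why: Proposed new method: Grignard addition to the aldehyde, 1,5-O-to-O Boc shift (11), loss of tert-butyl carbonate to o-quinone methide 12 (C11b=O, C10b=C8a), C-attack of the benzylic sulfonium ylide at C8a (betaine 13) and 5-exo-tet SN2 closure by O11b with inversion at C7a; the sulfide should fix C7a (S) through its open ylide face and the anti approach should fix C8a (S), giving the trans ring; the closest known reaction types are o-quinone methide generation from O-Boc salicylaldehydes and Grignard reagents, the [4+1] annulation of o-quinone methides with stabilised sulfur ylides, and isothiocineole-controlled benzylidene transfer; the remote carbonate on O13b, the bromide and the stilbene should be spectators under these basic conditions.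

**Step 7**
Reactants: 14 tert-butyl carbonate of the unit-a dihydrobenzofuran
Product: 15 bromophenol with the ampelopsin B skeleton (7aS,8aS,7bS): seven-membered ring closed by C7b–C10a; benzyl ethers on rings A and C (para) and on C11a and C13a of ring B; OH on C13b; Br on C14b
Conditions: CF3CO2H–CH2Cl2 (1:4), 0 °C → rt
Reagents that add atoms: none
Why: protonation of the stilbene at C8b gives the 4-alkoxybenzyl cation at C7b, which ring B captures at C10a in an intramolecular Friedel–Crafts alkylation (the acid cyclisation of ε-viniferin-type stilbenes to the ampelopsin B skeleton), C8a holding ring B on one face of the cation so that C7b should come out S, while the acid also cleaves the aryl carbonate.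

**Step 8**
Reactants: 15 bromophenol
Product: 16 salicylaldehyde: as 15 with CHO in place of Br on C14b
Conditions: n-BuLi (2.2 equiv), THF, −78 °C; then DMF, −78 → 0 °C; H2O
Reagents that add atoms: N,N-dimethylformamide, CN(C)C=O
Why: deprotonation of the phenol and bromine–lithium exchange give the ortho-lithiated phenoxide, which DMF formylates (Bouveault-type formylation); no stereocentre is touched.

**Step 9**
Reactants: 16 salicylaldehyde
Product: 17 aryl tert-butyl carbonate: as 16 with O13b carrying Boc
Conditions: Boc2O, DMAP (cat.), Et3N, CH2Cl2, rt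
Reagents that add atoms: di-tert-butyl dicarbonate, CC(C)(C)OC(=O)OC(=O)OC(C)(C)C
Why: DMAP-catalysed O-acylation of the salicylaldehyde hydroxyl installs the carbonate relay group next to the aldehyde.

**Step 10**
Reactants: 18 (1S,4S,5S)-isothiocineole; 8 1-(benzyloxy)-4-(chloromethyl)benzene
Product: 19 S-[4-(benzyloxy)benzyl] sulfonium tetrafluoroborate of (1S,4S,5S)-isothiocineole (benzyl exo on sulfur)
Conditions: NaBF4, CH2Cl2–H2O, rt
Reagents that add atoms: sodium tetrafluoroborate, [Na+].F[B-](F)(F)F
Why: same S-alkylation and anion exchange as in step 5, in the enantiomeric series.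

**Step 11**
Reactants: 17 aryl tert-butyl carbonate; 10 1,3-bis(benzyloxy)-5-bromobenzene; 19 sulfonium tetrafluoroborate of (1S,4S,5S)-isothiocineole
Product: 23 hepta-O-benzyl ether of the target (7aS,8aS,7bS,7cR,8cR; dihydrofuran of unit c trans), via carbonate-shifted phenoxide 20 (not isolated), via o-quinone methide 21 (not isolated), via betaine 22 (not isolated)
Conditions: 10, Mg, THF (Grignard reagent, 1.0 equiv); 17, THF, −78 °C; then ylide from 19 and LiN(SiMe3)2 (THF, −78 °C); −78 → 0 °C
Reagents that add atoms: none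
Why: Proposed new method: the Grignard reagent adds to the aldehyde, the magnesium alkoxide takes the Boc group from the neighbouring O13b (1,5-O-to-O shift, 20) and the freed phenoxide expels tert-butyl carbonate, dearomatising ring D to o-quinone methide 21; the benzylic sulfonium ylide then adds through carbon to C8c, which restores the aromatic ring (betaine 22), and phenoxide O13b displaces the sulfide at C7c. The closest known reaction types are the generation of o-quinone methides from O-Boc salicylaldehydes and Grignard reagents, the [4+1] annulation of o-quinone methides with carbonyl-stabilised sulfur or ammonium ylides, and isothiocineole-controlled benzylidene transfer to aldehydes and imines; their combination with a semi-stabilised chiral benzylic ylide is the new element. The furan ring closes in the 5-exo-tet mode by SN2 displacement with inversion at C7c. C7c is controlled by the sulfide, which fixes the ylide conformation and shields one ylide face, and C8c by the anti (aryl to aryl) approach of that face to the methide carbon, which maps onto the trans ring after inversion; a closure with SN1 character would likewise end in the trans ring. The step needs C-attack of the ylide at C8c ahead of every other nucleophile and reagent control over the chiral core: the substrate secures the first because the Boc group sits only on O13b beside the aldehyde, so the one electrophile unmasked is the C14b=C8c methide, whose capture restores the aromaticity of ring D, and the second because the nearest core stereocentre (C7b) lies 1,4 to C8c across the planar ring.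

**Step 12**
Reactants: 23 hepta-O-benzyl ether
Product: 24 target trimer CNP0136963.1 (7aS,8aS,7bS,7cR,8cR)
Conditions: H2 (1 atm), Pd/C, EtOAc–MeOH, rt
Reagents that add atoms: none
Why: hydrogenolysis of the seven aryl benzyl ethers should be faster than cleavage of the two cyclic benzylic C–O bonds, and no stereocentre is affected.

**Compound list**

1 | 5-iodobenzene-1,3-diol | Oc1cc(O)cc(I)c1 | starting material
2 | 1-(benzyloxy)-4-ethenylbenzene | C=Cc1ccc(OCc2ccccc2)cc1 | starting material
3 | 5-[(E)-2-(4-benzyloxyphenyl)ethenyl]benzene-1,3-diol | Oc1cc(O)cc(/C=C/c2ccc(OCc3ccccc3)cc2)c1 | intermediate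
4 | 2-[(E)-2-(4-benzyloxyphenyl)ethenyl]-4,6-dihydroxybenzaldehyde | O=Cc1c(O)cc(O)cc1/C=C/c1ccc(OCc2ccccc2)cc1 | intermediate
5 | 3-bromo-2-[(E)-2-(4-benzyloxyphenyl)ethenyl]-4,6-dihydroxybenzaldehyde | O=Cc1c(O)cc(O)c(Br)c1/C=C/c1ccc(OCc2ccccc2)cc1 | intermediate
6 | 3-bromo-2-[(E)-2-(4-benzyloxyphenyl)ethenyl]-4,6-bis(tert-butoxycarbonyloxy)benzaldehyde | O=Cc1c(OC(=O)OC(C)(C)C)cc(OC(=O)OC(C)(C)C)c(Br)c1/C=C/c1ccc(OCc2ccccc2)cc1 | intermediate
7 | (1R,4R,5R)-isothiocineole [(1R,4R,5R)-4,7,7-trimethyl-6-thiabicyclo[3.2.1]octane] | C[C@@H]1CC[C@@H]2C[C@H]1SC2(C)C | starting material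
8 | 1-(benzyloxy)-4-(chloromethyl)benzene | ClCc1ccc(OCc2ccccc2)cc1 | starting material
9 | S-[4-(benzyloxy)benzyl] sulfonium tetrafluoroborate of (1R,4R,5R)-isothiocineole, benzyl exo on sulfur | C[C@@H]1CC[C@@H]2C[C@H]1[S@@+](Cc1ccc(OCc3ccccc3)cc1)C2(C)C.F[B-](F)(F)F | intermediate
10 | 1,3-bis(benzyloxy)-5-bromobenzene | Brc1cc(OCc2ccccc2)cc(OCc2ccccc2)c1 | starting material
11 | bromomagnesium phenoxide (O11b) of the Grignard adduct of 6 after Boc shift; benzhydryl tert-butyl carbonate at C8a, carbinol carbon unspecified | [O-]c1cc(OC(=O)OC(C)(C)C)c(Br)c(/C=C/c2ccc(OCc3ccccc3)cc2)c1C(OC(=O)OC(C)(C)C)c1cc(OCc2ccccc2)cc(OCc2ccccc2)c1.[Mg+2].[Br-] | intermediate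
12 | o-quinone methide of ring D (C11b=O, C10b=C8a; methide geometry unspecified) | O=C1C=C(OC(=O)OC(C)(C)C)C(Br)=C(/C=C/c2ccc(OCc3ccccc3)cc2)C1=Cc1cc(OCc2ccccc2)cc(OCc2ccccc2)c1 | intermediate
13 | betaine: O11b phenoxide, C8a–C7a bond formed, C7a bearing the isothiocineole sulfonium | [O-]c1cc(OC(=O)OC(C)(C)C)c(Br)c(/C=C/c2ccc(OCc3ccccc3)cc2)c1[C@H](c1cc(OCc2ccccc2)cc(OCc2ccccc2)c1)[C@H](c1ccc(OCc2ccccc2)cc1)[S@@+]1[C@@H]2C[C@@H](CC[C@H]2C)C1(C)C | intermediate
14 | tert-butyl (2S,3S)-2-(4-benzyloxyphenyl)-3-[3,5-bis(benzyloxy)phenyl]-5-bromo-4-[(E)-2-(4-benzyloxyphenyl)ethenyl]-2,3-dihydro-1-benzofuran-6-yl carbonate | CC(C)(C)OC(=O)Oc1cc2O[C@H](c3ccc(OCc4ccccc4)cc3)[C@@H](c3cc(OCc4ccccc4)cc(OCc4ccccc4)c3)c2c(/C=C/c2ccc(OCc3ccccc3)cc2)c1Br | intermediate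
15 | bromophenol with the ampelopsin B skeleton (7aS,8aS,7bS); benzyl ethers on rings A and C (para) and on C11a and C13a of ring B; OH on C13b; Br on C14b | c1ccccc1COc1ccc([C@@H]2Cc3c4c(cc(O)c3Br)O[C@H](c3ccc(OCc5ccccc5)cc3)[C@H]4c3cc(OCc5ccccc5)cc(OCc5ccccc5)c32)cc1 | intermediate
16 | salicylaldehyde: as 15 with CHO on C14b | c1ccccc1COc1ccc([C@@H]2Cc3c4c(cc(O)c3C=O)O[C@H](c3ccc(OCc5ccccc5)cc3)[C@H]4c3cc(OCc5ccccc5)cc(OCc5ccccc5)c32)cc1 | intermediate
17 | as 16 with O13b as tert-butyl carbonate | c1ccccc1COc1ccc([C@@H]2Cc3c4c(cc(OC(=O)OC(C)(C)C)c3C=O)O[C@H](c3ccc(OCc5ccccc5)cc3)[C@H]4c3cc(OCc5ccccc5)cc(OCc5ccccc5)c32)cc1 | intermediate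
18 | (1S,4S,5S)-isothiocineole | C[C@H]1CC[C@H]2C[C@@H]1SC2(C)C | starting material
19 | S-[4-(benzyloxy)benzyl] sulfonium tetrafluoroborate of (1S,4S,5S)-isothiocineole, benzyl exo on sulfur | C[C@H]1CC[C@H]2C[C@@H]1[S@+](Cc1ccc(OCc3ccccc3)cc1)C2(C)C.F[B-](F)(F)F | intermediate
20 | bromomagnesium phenoxide (O13b) of the Grignard adduct of 17 after Boc shift; benzhydryl tert-butyl carbonate at C8c, carbinol carbon unspecified | c1ccccc1COc1ccc([C@@H]2Cc3c4c(cc([O-])c3C(OC(=O)OC(C)(C)C)c3cc(OCc5ccccc5)cc(OCc5ccccc5)c3)O[C@H](c3ccc(OCc5ccccc5)cc3)[C@H]4c3cc(OCc5ccccc5)cc(OCc5ccccc5)c32)cc1.[Mg+2].[Br-] | intermediate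
21 | o-quinone methide of ring D (C13b=O, C14b=C8c; methide geometry unspecified) | c1ccccc1COc1ccc([C@@H]2CC3=C4C(=CC(=O)C3=Cc3cc(OCc5ccccc5)cc(OCc5ccccc5)c3)O[C@H](c3ccc(OCc5ccccc5)cc3)[C@H]4c3cc(OCc5ccccc5)cc(OCc5ccccc5)c32)cc1 | intermediate
22 | betaine: O13b phenoxide, C8c–C7c bond formed, C7c bearing the isothiocineole sulfonium | c1ccccc1COc1ccc([C@@H]2Cc3c4c(cc([O-])c3[C@@H](c3cc(OCc5ccccc5)cc(OCc5ccccc5)c3)[C@@H](c3ccc(OCc5ccccc5)cc3)[S@+]3[C@H]5C[C@H](CC[C@@H]5C)C3(C)C)O[C@H](c3ccc(OCc5ccccc5)cc3)[C@H]4c3cc(OCc5ccccc5)cc(OCc5ccccc5)c32)cc1 | intermediate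
23 | hepta-O-benzyl ether of the target, (7aS,8aS,7bS,7cR,8cR) | c1ccccc1COc1ccc([C@@H]2Cc3c4c(cc5c3[C@@H](c3cc(OCc6ccccc6)cc(OCc6ccccc6)c3)[C@H](c3ccc(OCc6ccccc6)cc3)O5)O[C@H](c3ccc(OCc6ccccc6)cc3)[C@H]4c3cc(OCc6ccccc6)cc(OCc6ccccc6)c32)cc1 | intermediate
24 | target trimer CNP0136963.1, (7aS,8aS,7bS,7cR,8cR) | Oc1ccc([C@@H]2Cc3c4c(cc5c3[C@@H](c3cc(O)cc(O)c3)[C@H](c3ccc(O)cc3)O5)O[C@H](c3ccc(O)cc3)[C@H]4c3cc(O)cc(O)c32)cc1 | target

**Step count and risks**

Total steps: 12 (ten on the main line, two for the sulfonium salts). Longest linear sequence: 10 steps (1, 2, 3, 4, 6, 7, 8, 9, 11, 12).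

Steps most likely to fail:

Step 11. The semi-stabilised ylide may be lost before 21 forms, residual Grignard reagent may add to 21, or facial selectivity may erode if the chiral core opposes the reagent. Fallback from 17, returning at 23: 21 is generated as in step 11 but trapped with an ester-stabilised ylide, the ylide class for which the [4+1] annulation with o-quinone methides is established ((2-ethoxy-2-oxoethyl)dimethylsulfonium bromide with Cs2CO3, or the cinchona-derived ammonium ylide of ethyl bromoacetate for enantiocontrol). This should give the ethyl trans-2,3-dihydrobenzofuran-2-carboxylate F1, and any C8c epimer is separated at this stage. Saponification with LiOH (THF–H2O) gives the carboxylic acid F2. Decarboxylative arylation of this α-oxy acid with 1-(benzyloxy)-4-iodobenzene (NiCl2·glyme, 4,4'-di-tert-butyl-2,2'-bipyridine, Ir[dF(CF3)ppy]2(dtbbpy)PF6, Cs2CO3, blue light) should place ring E trans to ring F and give 23.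

Step 6. The same processes apply as in step 11, with added steric pressure from the neighbouring styryl group on the methide carbon. Fallback from 6, returning at 15: 12 is generated as in step 6 and trapped with the same ester-stabilised ylide (enantioselective cinchona-ammonium variant) to give the ethyl trans-2,3-dihydrobenzofuran-2-carboxylate F3. LiOH cleaves the ester and the aryl carbonate to give the hydroxy acid F4. The decarboxylative arylation described above (the aryl iodide reacting ahead of the hindered aryl bromide) gives the phenol F5; scrambling of the alkene geometry by the photocatalyst is immaterial. CF3CO2H as in step 7 then closes the seven-membered ring to 15.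

Step 7. Competing ionisation of the C7a–O bond may open the dihydrofuran of unit a and lead to indane formation, the Boc-derived cation may tert-butylate ring B, benzyl ethers may be lost, or ring B may add to the wrong face of C7b. Fallback from 14, returning at 15: the C7b cation is generated from a carbinol instead of by protonation of the alkene. Markovnikov oxymercuration–demercuration (Hg(OAc)2, THF–H2O; then NaBH4) places the hydroxyl on C7b to give the benzylic alcohol F6 (both carbinol epimers). Ionisation with catalytic Bi(OTf)3 (CH2Cl2, −40 °C) closes the ring to the aryl carbonate F7. K2CO3 in MeOH removes the carbonate to give 15.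

**Further compounds**

F1 | step 11 | ethyl ester analogue of 23: CO2Et in place of ring E on C7c, trans to ring F | c1ccccc1COc1ccc([C@@H]2Cc3c4c(cc5c3[C@@H](c3cc(OCc6ccccc6)cc(OCc6ccccc6)c3)[C@H](C(=O)OCC)O5)O[C@H](c3ccc(OCc6ccccc6)cc3)[C@H]4c3cc(OCc6ccccc6)cc(OCc6ccccc6)c32)cc1
F2 | step 11 | carboxylic acid from F1 (CO2H on C7c) | c1ccccc1COc1ccc([C@@H]2Cc3c4c(cc5c3[C@@H](c3cc(OCc6ccccc6)cc(OCc6ccccc6)c3)[C@H](C(=O)O)O5)O[C@H](c3ccc(OCc6ccccc6)cc3)[C@H]4c3cc(OCc6ccccc6)cc(OCc6ccccc6)c32)cc1
F3 | step 6 | ethyl trans-3-[3,5-bis(benzyloxy)phenyl]-5-bromo-4-[(E)-2-(4-benzyloxyphenyl)ethenyl]-6-(tert-butoxycarbonyloxy)-2,3-dihydro-1-benzofuran-2-carboxylate (C8a as in 14) | CC(C)(C)OC(=O)Oc1cc2O[C@H](C(=O)OCC)[C@@H](c3cc(OCc4ccccc4)cc(OCc4ccccc4)c3)c2c(/C=C/c2ccc(OCc3ccccc3)cc2)c1Br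
F4 | step 6 | trans-3-[3,5-bis(benzyloxy)phenyl]-5-bromo-4-[(E)-2-(4-benzyloxyphenyl)ethenyl]-6-hydroxy-2,3-dihydro-1-benzofuran-2-carboxylic acid | Oc1cc2O[C@H](C(=O)O)[C@@H](c3cc(OCc4ccccc4)cc(OCc4ccccc4)c3)c2c(/C=C/c2ccc(OCc3ccccc3)cc2)c1Br
F5 | step 6 | (2S,3S)-2-(4-benzyloxyphenyl)-3-[3,5-bis(benzyloxy)phenyl]-5-bromo-4-[(E)-2-(4-benzyloxyphenyl)ethenyl]-2,3-dihydro-1-benzofuran-6-ol | Oc1cc2O[C@H](c3ccc(OCc4ccccc4)cc3)[C@@H](c3cc(OCc4ccccc4)cc(OCc4ccccc4)c3)c2c(/C=C/c2ccc(OCc3ccccc3)cc2)c1Br
F6 | step 7 | C7b carbinol from 14: 4-[2-(4-benzyloxyphenyl)-2-hydroxyethyl] analogue of 14, carbinol carbon unspecified | CC(C)(C)OC(=O)Oc1cc2O[C@H](c3ccc(OCc4ccccc4)cc3)[C@@H](c3cc(OCc4ccccc4)cc(OCc4ccccc4)c3)c2c(CC(O)c2ccc(OCc3ccccc3)cc2)c1Br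
F7 | step 7 | tert-butyl carbonate of 15 (Boc on O13b) | c1ccccc1COc1ccc([C@@H]2Cc3c4c(cc(OC(=O)OC(C)(C)C)c3Br)O[C@H](c3ccc(OCc5ccccc5)cc3)[C@H]4c3cc(OCc5ccccc5)cc(OCc5ccccc5)c32)cc1
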